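The amounts of substrate in the birch and larch runs stayed near one level while the feed went on, so I took that level as the quantity to carry.

| setting | birch | larch | flask |
|---|---|---|---|
| substrate | 0.032 M (fed, over 25 min) | 0.047 M (fed, over 25 min) | 0.063 M (fed, over 25 min) |
| acid | 0.189 mM | 0.189 mM | 0.189 mM |
| remark | run made earlier | run made earlier |  |
| time |  |  | 25 min |

| run | time / min | target / % | substrate / % |
|---|---|---|---|
| birch | 1.33 | 2.8 | 2.1 |
| birch | 2.50 | 8.0 | 2.3 |
| birch | 4.00 | 13.5 | 1.9 |
| birch | 8.00 | 29.2 | 1.1 |
| birch | 15.0 | 58.8 | 1.8 |
| larch | 1.33 | 4.5 | 1.3 |
| larch | 2.50 | 8.1 | 1.0 |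
| larch | 4.00 | 13.7 | 1.8 |
| larch | 8.00 | 31.3 | 2.2 |
| larch | 15.0 | 57.4 | 2.7 |

(readings scatter by 0.5 percentage points)

- acid is the free proton; pH is minus the decimal logarithm of its molar concentration
- a species is counted by the substrate in it: one side product counts as two
- steps thought possible: substrate + acid -> weak acid + acid + target; weak acid <-> conjugate base + acid; substrate -> weak acid + target; substrate + target -> side product
- percentages count the whole charge, also what has not yet gone in

- amount of target in percent of the substrate charged, at 5.0 min, 12 min and 25 min

The 10 substrate readings averaged 1.82% of the charge, and they showed no clear trend between the two charges at equal c(acid), as pseudo-first-order consumption would. That level times the dosing time is 0.455 min. I called this the lag, the average stay of substrate in the flask before it becomes target, so target should follow the feed line late by the lag, as (t − lag)/dosing time. At 15.0 min this gave 58.2%, and the birch and larch runs read 58.8% and 57.4%.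

The new flask had the same c(acid), so I kept the lag and reckoned 18.2%, 46.2% and 98.2%. The forecast, reading “effectively first-order consumption”, gave 18.1%, 46% and 97.5%, lower than mine at the end.

The flask gave 18.0%, 45.8% and 96.9%, and the forecast stood within its tolerance.

    substrate + acid → weak acid + acid + target (k = 11000 M⁻¹ min⁻¹)
    weak acid ⇌ conjugate base + acid, settled at all times (K = 6.30 × 10⁻⁹ M)
    substrate → weak acid + target (k = 6.50 × 10⁻⁵ min⁻¹)
    substrate + target → side product (k = 0.410 M⁻¹ min⁻¹)

During the feed, substrate + acid ran in the flask on a standing substrate of 1.88% at 25.0 min, with a half-life of 0.33 min, and turned over 97.5% of the charge, half of it by 12.7 min. Beside it, substrate + target made 1.17% side product by 25.0 min, the half-life of target by that step, 24 h at 12.7 min, being long against 25 min. That standing substrate makes the flask's lag 0.470 min. With c(acid) taken as halved at 2 times the dilution, a lag of 0.910 min reckons 96.4% for that thin flask, which stood at 95.2%, under the 97.5% of the forecast for the new flask.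

The runs stem from a simulated flask for an exercise, and the scatter is random.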